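**Retrosynthetic overview**

1. Target 24 ⇐ alkene 20 (Shi epoxide, bromide opening with inversion, tertiary OH → Cl through a bromonium ion, desilylation); 20 ⇐ ketone 16 (Wittig; exo-face Giese addition of the tertiary ring radical made by hydrogen-atom transfer to an exocyclic methylene).
2. 16 ⇐ 15 by reductive removal of a relay chlorine (exo-protonation of the enolate sets the ring CH) and of the sulfonyl group.
3. Key disconnection: in the 7-oxabicyclo[2.2.1]heptane the ether oxygen O7 joins the bridgeheads C1 and C4, and these are also spanned by the unsubstituted ethano bridge C5–C6. This oxolane-plus-CH2CH2 pattern is the retron of a five-membered carbonyl ylide (C1–O7–C4) adding to an ethylene equivalent, so C4–C5 and C6–C1 are formed together (15 ⇐ diazo diketone 12 + phenyl vinyl sulfone 13).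
4. Ring order: the oxolane ring first (acetyl oxygen closes onto the rhodium carbene), the six-membered carbocycle second, both in step 8. A catalyst-set C–Cl stereocentre next to the ylide relays the absolute configuration to both bridgeheads and is then deleted.
5. 12 ⇐ tert-butyl acetoacetate 6 + iodide 5; 5 comes from (S)-linalool 1 (ozonolysis, alkoxy-radical fragmentation), which supplies the carbinol stereocentre.

Key step: step 8

Remark: ring positions are numbered the same way throughout (C1 = CH bridgehead, C2 = neighbouring ring carbon, C3 = ring carbon bearing the pentenyl chain, C4 = methyl-bearing bridgehead, C5/C6 = ethano bridge with C5 next to C4, O7 = bridge oxygen; not always lowest locants), and (S)-linalool is assumed to be at hand in high enantiomeric purity.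

**Route**

Step 1
Reactants: 1 (S)-linalool
Product: 2 (5S)-5-ethenyl-5-methyloxolan-2-ol
Conditions: O3, CH2Cl2/MeOH, NaHCO3, −78 °C, Sudan Red indicator; then Me2S, −78 → 25 °C
Reagents that add atoms: ozone, [O-][O+]=O
Why: Ozonolysis (Criegee) stopped at the indicator end point should cleave only the electron-rich trisubstituted alkene, and the 4-hydroxy aldehyde closes to the lactol with the carbinol stereocentre of 1 untouched.

Step 2
Reactants: 2 (5S)-5-ethenyl-5-methyloxolan-2-ol
Product: 3 (3S)-5-iodo-3-methylpent-1-en-3-yl formate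
Conditions: PhI(OAc)2, I2, CH2Cl2, hν (visible light), 25 °C
Reagents that add atoms: iodine, II
Why: Suárez alkoxy-radical β-fragmentation: the lactol hypoiodite gives an anomeric alkoxy radical whose ring C–C bond breaks to a formate and a primary radical that iodine traps, so one carbon is excised without touching the stereocentre.

Step 3
Reactants: 3 (3S)-5-iodo-3-methylpent-1-en-3-yl formate
Product: 5 triethyl{[(3S)-5-iodo-3-methylpent-1-en-3-yl]oxy}silane, via iodo alcohol 4 (not isolated)
Conditions: K2CO3 (cat.), MeOH, 0 °C; evaporate; then TESOTf, 2,6-lutidine, CH2Cl2, −78 → 0 °C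
Reagents that add atoms: triethylsilyl trifluoromethanesulfonate, CC[Si](CC)(CC)OS(=O)(=O)C(F)(F)F
Why: Formate transesterification followed by silyl-triflate silylation of the tertiary alcohol installs a group meant to last until the final step; no stereocentre is involved.

Step 4
Reactants: 5 triethyl{[(3S)-5-iodo-3-methylpent-1-en-3-yl]oxy}silane; 6 tert-butyl 3-oxobutanoate
Product: 7 tert-butyl (5S)-2-acetyl-5-methyl-5-[(triethylsilyl)oxy]hept-6-enoate
Conditions: NaH, THF/DMF, 0 °C; then 5, 50 °C
Reagents that add atoms: none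
Why: C-Alkylation (SN2) of the acetoacetate sodium enolate by the unhindered primary iodide; the new α-centre forms as both epimers, which does not matter because step 5 fixes it.

Step 5
Reactants: 7 tert-butyl (5S)-2-acetyl-5-methyl-5-[(triethylsilyl)oxy]hept-6-enoate
Product: 8 tert-butyl (2R,5S)-2-acetyl-2-chloro-5-methyl-5-[(triethylsilyl)oxy]hept-6-enoate
Conditions: NCS, Cu(OTf)2 (10 mol%), Ph-box ligand (11 mol%, the enantiomer that gives 2R), Et2O, 25 °C
Reagents that add atoms: N-chlorosuccinimide, O=C1CCC(=O)N1Cl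
Why: Catalytic enantioselective α-chlorination of an α-substituted β-keto ester through its chiral copper bis(oxazoline) enolate, in which the ligand and not the remote carbinol centre should set the quaternary C–Cl stereocentre (2R); any 2S epimer is carried on and removed as a diastereomer at bicyclic 16.

Step 6
Reactants: 8 tert-butyl (2R,5S)-2-acetyl-2-chloro-5-methyl-5-[(triethylsilyl)oxy]hept-6-enoate
Product: 10 (2R,5S)-2-acetyl-2-chloro-5-methyl-5-[(triethylsilyl)oxy]hept-6-enoic acid, via trimethylsilyl ester 9 (not isolated)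
Conditions: TMSOTf, 2,6-lutidine, CH2Cl2, 0 °C; then pH 4 phosphate buffer, 0 °C
Reagents that add atoms: none
Why: Silyl-triflate cleavage of the tert-butyl ester (loss of isobutene) under non-protic conditions should spare the tertiary allylic silyl ether, and mild hydrolysis frees the α,α-disubstituted β-keto acid, which cannot epimerise and is kept cold against decarboxylation.

Step 7
Reactants: 10 (2R,5S)-2-acetyl-2-chloro-5-methyl-5-[(triethylsilyl)oxy]hept-6-enoic acid
Product: 12 (3R,6S)-3-acetyl-3-chloro-1-diazo-6-methyl-6-[(triethylsilyl)oxy]oct-7-en-2-one, via mixed carbonic anhydride 11 (not isolated)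
Conditions: i-BuOCOCl, N-methylmorpholine, THF, −20 °C; then CH2N2, Et2O, −20 → 0 °C
Reagents that add atoms: diazomethane, C=[N+]=[N-]
Why: Acylation of diazomethane by the mixed carbonic anhydride (first stage of an Arndt–Eistert sequence) turns the carboxyl carbon into the α-diazo ketone without touching the quaternary centre.

Step 8
Reactants: 12 (3R,6S)-3-acetyl-3-chloro-1-diazo-6-methyl-6-[(triethylsilyl)oxy]oct-7-en-2-one; 13 phenyl vinyl sulfone
Product: 15 (1R,3R,4S,5S)-3-chloro-4-methyl-3-{(3S)-3-methyl-3-[(triethylsilyl)oxy]pent-4-en-1-yl}-5-(phenylsulfonyl)-7-oxabicyclo[2.2.1]heptan-2-one, via carbonyl ylide 14 (not isolated)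
Conditions: Rh2(OAc)4 (1 mol%), 13 (5 equiv), CH2Cl2, 25 °C, slow addition of 12
Reagents that add atoms: none
Why: Dirhodium tetraacetate removes N2 from the diazo ketone and the acetyl oxygen closes onto the electrophilic carbene carbon (five-membered ring O7–C4–C3–C2–C1, closure by carbonyl lone-pair attack) to give the acyl-stabilised cyclic carbonyl ylide 14; this adds across C4 and C1 to the vinyl sulfone in a concerted [3+2] cycloaddition that makes C4–C5 and C6–C1 together and so closes the six-membered carbocycle of the bicycle. The closest known reaction is the rhodium-carbenoid tandem cyclisation–cycloaddition of 1-diazo-2,4-diones with a quaternary C3, which gives five-membered carbonyl ylides that add to electron-poor alkenes. The two bridgehead stereocentres are locked to each other by suprafacial addition to the planar ylide and are set in the absolute sense by the chlorinated quaternary C3 beside the oxocarbenium terminus: the sulfone should approach anti to the pentenyl chain and syn to the small, σ-accepting C–Cl bond, which places Cl endo. The quaternary C3 also blocks tautomerisation of the ylide to a 3(2H)-furanone. Regiochemistry (sulfonyl carbon at C5, from union of the nucleophilic C1 terminus with the β-carbon of the sulfone) and the exo/endo position of the sulfonyl group are of no consequence, since step 9 removes that group. The step needs facial selectivity and intermolecular capture that outruns addition to the remote vinyl group; the Cl/alkyl difference at C3 and the excess of reactive dipolarophile are meant to secure both.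

Step 9
Reactants: 15 (1R,3R,4S,5S)-3-chloro-4-methyl-3-{(3S)-3-methyl-3-[(triethylsilyl)oxy]pent-4-en-1-yl}-5-(phenylsulfonyl)-7-oxabicyclo[2.2.1]heptan-2-one
Product: 16 (1R,3R,4S)-4-methyl-3-{(3S)-3-methyl-3-[(triethylsilyl)oxy]pent-4-en-1-yl}-7-oxabicyclo[2.2.1]heptan-2-one
Conditions: Na/Hg (6%), Na2HPO4, MeOH/THF, −20 °C
Reagents that add atoms: none
Why: Dissolving-metal reduction turns the α-chloro ketone into a sodium enolate that methanol should protonate kinetically from the open exo face (H exo, pentenyl chain endo at C3) and replaces the phenylsulfonyl group by hydrogen (reductive desulfonylation), so all isomers of 15 at the sulfonyl carbon converge.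

Step 10
Reactants: 16 (1R,3R,4S)-4-methyl-3-{(3S)-3-methyl-3-[(triethylsilyl)oxy]pent-4-en-1-yl}-7-oxabicyclo[2.2.1]heptan-2-one
Product: 17 (1R,3S,4S)-4-methyl-2-methylidene-3-{(3S)-3-methyl-3-[(triethylsilyl)oxy]pent-4-en-1-yl}-7-oxabicyclo[2.2.1]heptane
Conditions: Zn, CH2Br2, TiCl4, THF/CH2Cl2, 0 → 25 °C
Reagents that add atoms: dibromomethane, BrCBr
Why: Takai–Lombardo methylenation is non-basic and works on hindered ketones, so the epimerisable C3 centre next to the carbonyl should be preserved.

Step 11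
Reactants: 17 (1R,3S,4S)-4-methyl-2-methylidene-3-{(3S)-3-methyl-3-[(triethylsilyl)oxy]pent-4-en-1-yl}-7-oxabicyclo[2.2.1]heptane; 18 acrolein
Product: 19 3-{(1R,2S,3S,4S)-2,4-dimethyl-3-[(3S)-3-methyl-3-(triethylsilyloxy)pent-4-en-1-yl]-7-oxabicyclo[2.2.1]heptan-2-yl}propanal
Conditions: Fe(acac)3 (30 mol%), PhSiH3, 18 (3 equiv), EtOH/ethylene glycol, 60 °C
Reagents that add atoms: none
Why: Hydrogen-atom-transfer-initiated Giese reaction: the iron hydride should add H• to the 1,1-disubstituted exocyclic alkene faster than to the monosubstituted vinyl group, and the tertiary C2 radical should add to acrolein from the exo face, which makes the quaternary centre with the new chain exo and the new methyl endo.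

Step 12
Reactants: 19 3-{(1R,2S,3S,4S)-2,4-dimethyl-3-[(3S)-3-methyl-3-(triethylsilyloxy)pent-4-en-1-yl]-7-oxabicyclo[2.2.1]heptan-2-yl}propanal
Product: 20 triethyl{[(3S)-5-{(1R,2S,3S,4S)-2,4-dimethyl-2-(4-methylpent-3-en-1-yl)-7-oxabicyclo[2.2.1]heptan-3-yl}-3-methylpent-1-en-3-yl]oxy}silane
Conditions: i-PrPPh3I, n-BuLi, THF, 0 °C; then 19, −78 → 25 °C
Reagents that add atoms: isopropyltriphenylphosphonium iodide, CC(C)[P+](c1ccccc1)(c1ccccc1)c1ccccc1.[I-]
Why: Wittig olefination with the non-stabilised isopropylidene ylide converts the aldehyde into the trisubstituted alkene; no alkene geometry arises because the new terminus carries two methyl groups.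

Step 13
Reactants: 20 triethyl{[(3S)-5-{(1R,2S,3S,4S)-2,4-dimethyl-2-(4-methylpent-3-en-1-yl)-7-oxabicyclo[2.2.1]heptan-3-yl}-3-methylpent-1-en-3-yl]oxy}silane
Product: 21 triethyl{[(3S)-5-{(1R,2S,3S,4S)-2-{2-[(2R)-3,3-dimethyloxiran-2-yl]ethyl}-2,4-dimethyl-7-oxabicyclo[2.2.1]heptan-3-yl}-3-methylpent-1-en-3-yl]oxy}silane
Conditions: D-fructose-derived Shi ketone (30 mol%), KHSO5 (as 2KHSO5·KHSO4·K2SO4), K2CO3, Bu4NHSO4, MeCN/CH2(OMe)2/aq. Na2B4O7, 0 °C
Reagents that add atoms: potassium peroxymonosulfate, [K+].[O-]S(=O)(=O)OO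
Why: Shi epoxidation: the chiral dioxirane should epoxidise the electron-rich trisubstituted alkene and leave the monosubstituted vinyl group, and the D-fructose-derived catalyst should give the (R)-epoxide by reagent control (spiro transition state).

Step 14
Reactants: 21 triethyl{[(3S)-5-{(1R,2S,3S,4S)-2-{2-[(2R)-3,3-dimethyloxiran-2-yl]ethyl}-2,4-dimethyl-7-oxabicyclo[2.2.1]heptan-3-yl}-3-methylpent-1-en-3-yl]oxy}silane
Product: 22 (3S)-3-bromo-5-{(1R,2S,3S,4S)-2,4-dimethyl-3-[(3S)-3-methyl-3-(triethylsilyloxy)pent-4-en-1-yl]-7-oxabicyclo[2.2.1]heptan-2-yl}-2-methylpentan-2-ol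
Conditions: Li2NiBr4, THF, 0 → 25 °C
Reagents that add atoms: dilithium tetrabromonickelate, [Li+].[Li+].[Ni+2].[Br-].[Br-].[Br-].[Br-]
Why: Epoxide opening by soft bromide at the less substituted carbon (SN2) should invert that centre to the (S)-bromide and leave the tertiary alcohol.

Step 15
Reactants: 22 (3S)-3-bromo-5-{(1R,2S,3S,4S)-2,4-dimethyl-3-[(3S)-3-methyl-3-(triethylsilyloxy)pent-4-en-1-yl]-7-oxabicyclo[2.2.1]heptan-2-yl}-2-methylpentan-2-ol
Product: 23 triethyl{[(3S)-5-{(1R,2S,3S,4S)-2-[(3S)-3-bromo-4-chloro-4-methylpentyl]-2,4-dimethyl-7-oxabicyclo[2.2.1]heptan-3-yl}-3-methylpent-1-en-3-yl]oxy}silane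
Conditions: 1-chloro-N,N,2-trimethylprop-1-en-1-amine, CH2Cl2, 0 → 25 °C
Reagents that add atoms: 1-chloro-N,N,2-trimethylprop-1-en-1-amine, CC(C)=C(Cl)N(C)C
Why: Alcohol-to-chloride conversion under neutral conditions: the α-chloro enamine makes an alkoxyiminium chloride whose ionisation is assisted by the neighbouring bromine (bromonium ion), and chloride opens it at the tertiary carbon, so the C–Br stereocentre is retained.

Step 16
Reactants: 23 triethyl{[(3S)-5-{(1R,2S,3S,4S)-2-[(3S)-3-bromo-4-chloro-4-methylpentyl]-2,4-dimethyl-7-oxabicyclo[2.2.1]heptan-3-yl}-3-methylpent-1-en-3-yl]oxy}silane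
Product: 24 (3S)-5-{(1R,2S,3S,4S)-2-[(3S)-3-bromo-4-chloro-4-methylpentyl]-2,4-dimethyl-7-oxabicyclo[2.2.1]heptan-3-yl}-3-methylpent-1-en-3-ol (CNP0297543.1)
Conditions: HF·pyridine, pyridine, THF, 0 °C
Reagents that add atoms: none
Why: Buffered fluoride cleavage of the silyl ether should leave the tertiary allylic alcohol, the secondary bromide and the tertiary chloride untouched.

**Compound list**

1 | (3S)-3,7-dimethylocta-1,6-dien-3-ol, (S)-linalool | C=C[C@@](C)(O)CCC=C(C)C | starting material
2 | (5S)-5-ethenyl-5-methyloxolan-2-ol (both anomers) | C=C[C@]1(C)CCC(O)O1 | intermediate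
3 | (3S)-5-iodo-3-methylpent-1-en-3-yl formate | C=C[C@@](C)(OC=O)CCI | intermediate
4 | (3S)-5-iodo-3-methylpent-1-en-3-ol | C=C[C@@](C)(O)CCI | intermediate (not isolated)
5 | triethyl{[(3S)-5-iodo-3-methylpent-1-en-3-yl]oxy}silane | C=C[C@@](C)(O[Si](CC)(CC)CC)CCI | intermediate
6 | tert-butyl 3-oxobutanoate | CC(=O)CC(=O)OC(C)(C)C | starting material
7 | tert-butyl (5S)-2-acetyl-5-methyl-5-[(triethylsilyl)oxy]hept-6-enoate (both C2 epimers) | C=C[C@@](C)(O[Si](CC)(CC)CC)CCC(C(C)=O)C(=O)OC(C)(C)C | intermediate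
8 | tert-butyl (2R,5S)-2-acetyl-2-chloro-5-methyl-5-[(triethylsilyl)oxy]hept-6-enoate | C=C[C@@](C)(O[Si](CC)(CC)CC)CC[C@@](Cl)(C(C)=O)C(=O)OC(C)(C)C | intermediate
9 | trimethylsilyl (2R,5S)-2-acetyl-2-chloro-5-methyl-5-[(triethylsilyl)oxy]hept-6-enoate | C=C[C@@](C)(O[Si](CC)(CC)CC)CC[C@@](Cl)(C(C)=O)C(=O)O[Si](C)(C)C | intermediate (not isolated)
10 | (2R,5S)-2-acetyl-2-chloro-5-methyl-5-[(triethylsilyl)oxy]hept-6-enoic acid | C=C[C@@](C)(O[Si](CC)(CC)CC)CC[C@@](Cl)(C(C)=O)C(=O)O | intermediate
11 | mixed anhydride of 10 with isobutyl hydrogen carbonate | C=C[C@@](C)(O[Si](CC)(CC)CC)CC[C@@](Cl)(C(C)=O)C(=O)OC(=O)OCC(C)C | intermediate (not isolated)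
12 | (3R,6S)-3-acetyl-3-chloro-1-diazo-6-methyl-6-[(triethylsilyl)oxy]oct-7-en-2-one | C=C[C@@](C)(O[Si](CC)(CC)CC)CC[C@@](Cl)(C(C)=O)C(=O)C=[N+]=[N-] | intermediate
13 | (ethenesulfonyl)benzene, phenyl vinyl sulfone | C=CS(=O)(=O)c1ccccc1 | starting material
14 | carbonyl ylide: 4-chloro-5-methyl-4-{(3S)-3-methyl-3-[(triethylsilyl)oxy]pent-4-en-1-yl}-3-oxo-3,4-dihydro-2H-furan-1-ium-2-ide (configuration at the chlorinated carbon as in 12) | C=C[C@@](C)(O[Si](CC)(CC)CC)CC[C@]1(Cl)C(=O)[CH-][O+]=C1C | intermediate (not isolated)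
15 | (1R,3R,4S,5S)-3-chloro-4-methyl-3-{(3S)-3-methyl-3-[(triethylsilyl)oxy]pent-4-en-1-yl}-5-(phenylsulfonyl)-7-oxabicyclo[2.2.1]heptan-2-one (Cl endo; exo-sulfonyl isomer drawn) | C=C[C@@](C)(O[Si](CC)(CC)CC)CC[C@]1(Cl)C(=O)[C@H]2C[C@H](S(=O)(=O)c3ccccc3)[C@]1(C)O2 | intermediate
16 | (1R,3R,4S)-4-methyl-3-{(3S)-3-methyl-3-[(triethylsilyl)oxy]pent-4-en-1-yl}-7-oxabicyclo[2.2.1]heptan-2-one (side chain endo) | C=C[C@@](C)(O[Si](CC)(CC)CC)CC[C@H]1C(=O)[C@H]2CC[C@]1(C)O2 | intermediate
17 | (1R,3S,4S)-4-methyl-2-methylidene-3-{(3S)-3-methyl-3-[(triethylsilyl)oxy]pent-4-en-1-yl}-7-oxabicyclo[2.2.1]heptane | C=C[C@@](C)(O[Si](CC)(CC)CC)CC[C@H]1C(=C)[C@H]2CC[C@]1(C)O2 | intermediate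
18 | prop-2-enal, acrolein | C=CC=O | starting material
19 | 3-{(1R,2S,3S,4S)-2,4-dimethyl-3-[(3S)-3-methyl-3-(triethylsilyloxy)pent-4-en-1-yl]-7-oxabicyclo[2.2.1]heptan-2-yl}propanal | C=C[C@@](C)(O[Si](CC)(CC)CC)CC[C@H]1[C@](C)(CCC=O)[C@H]2CC[C@]1(C)O2 | intermediate
20 | triethyl{[(3S)-5-{(1R,2S,3S,4S)-2,4-dimethyl-2-(4-methylpent-3-en-1-yl)-7-oxabicyclo[2.2.1]heptan-3-yl}-3-methylpent-1-en-3-yl]oxy}silane | C=C[C@@](C)(O[Si](CC)(CC)CC)CC[C@H]1[C@](C)(CCC=C(C)C)[C@H]2CC[C@]1(C)O2 | intermediate
21 | triethyl{[(3S)-5-{(1R,2S,3S,4S)-2-{2-[(2R)-3,3-dimethyloxiran-2-yl]ethyl}-2,4-dimethyl-7-oxabicyclo[2.2.1]heptan-3-yl}-3-methylpent-1-en-3-yl]oxy}silane | C=C[C@@](C)(O[Si](CC)(CC)CC)CC[C@H]1[C@](C)(CC[C@H]3OC3(C)C)[C@H]2CC[C@]1(C)O2 | intermediate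
22 | (3S)-3-bromo-5-{(1R,2S,3S,4S)-2,4-dimethyl-3-[(3S)-3-methyl-3-(triethylsilyloxy)pent-4-en-1-yl]-7-oxabicyclo[2.2.1]heptan-2-yl}-2-methylpentan-2-ol | C=C[C@@](C)(O[Si](CC)(CC)CC)CC[C@H]1[C@](C)(CC[C@H](Br)C(C)(C)O)[C@H]2CC[C@]1(C)O2 | intermediate
23 | triethyl{[(3S)-5-{(1R,2S,3S,4S)-2-[(3S)-3-bromo-4-chloro-4-methylpentyl]-2,4-dimethyl-7-oxabicyclo[2.2.1]heptan-3-yl}-3-methylpent-1-en-3-yl]oxy}silane | C=C[C@@](C)(O[Si](CC)(CC)CC)CC[C@H]1[C@](C)(CC[C@H](Br)C(C)(C)Cl)[C@H]2CC[C@]1(C)O2 | intermediate
24 | (3S)-5-{(1R,2S,3S,4S)-2-[(3S)-3-bromo-4-chloro-4-methylpentyl]-2,4-dimethyl-7-oxabicyclo[2.2.1]heptan-3-yl}-3-methylpent-1-en-3-ol | C=C[C@@](C)(O)CC[C@H]1[C@](C)(CC[C@H](Br)C(C)(C)Cl)[C@H]2CC[C@]1(C)O2 | target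

**Count and risks**

Total step count: 16. Longest linear sequence: 16 steps (1 → 24).

Steps most likely to fail:

Step 8. The ylide may be captured intramolecularly by the vinyl group of its own side chain, or may dimerise, faster than it adds to the vinyl sulfone; facial selectivity at the chlorinated carbon may also be incomplete. If the facial preference turns out to be the reverse, the enantiomeric ligand in step 5 corrects the series. The fallback sets out from 12 and comes back at 16. Under the same Rh2(OAc)4 catalysis, 12 is combined with (E)-1,2-bis(phenylsulfonyl)ethene, a much more reactive acetylene equivalent, to give the trans-bis-sulfone adduct F1. Na/Hg in buffered MeOH then removes the chlorine (exo-protonation of the enolate) and eliminates the two vicinal sulfonyl groups reductively to the oxanorbornenone F2, which avoids protonation of a carbanion β to the bridge oxygen. Diimide (from KO2CN=NCO2K and AcOH) should saturate only the strained ring alkene and return 16.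

Step 11. Hydrogen-atom transfer may also reach the side-chain vinyl group, and the tertiary radical may be reduced, or acrolein oligomerised, instead of giving the Giese product. The fallback sets out from 16 and comes back at 19; it makes the same tertiary radical from a defined precursor. MeMgCl/CeCl3 adds to the ketone from the exo face to give the tertiary alcohol F3. Methyl chlorooxoacetate with Et3N/DMAP gives the methyl oxalate F4, and CsOH gives the cesium oxalate F5. Visible-light photoredox coupling (Ir[dF(CF3)ppy]2(dtbbpy)PF6, aqueous DME/DMF) with methyl acrylate then gives the exo-Giese product, the methyl ester F6, and DIBAL at −78 °C reduces it to 19.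

Step 15. Ionisation of the tertiary alcohol may end in elimination to the isopropenyl bromide, or in loss of the tertiary allylic silyl ether, rather than in chloride capture. The fallback sets out from 21 and comes back at 23; it reverses the order of halogen introduction. TiCl(Oi-Pr)3 in CH2Cl2 at low temperature opens the epoxide with chloride at the tertiary carbon to give the chlorohydrin F7 (configuration of the carbinol carbon retained). Chloromethanesulfonyl chloride/pyridine gives the chloromethanesulfonate F8, and LiBr in DMF displaces it with inversion to give 23.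

**Further compounds**

F1 | step 8 | trans-5,6-bis(phenylsulfonyl) analogue of 15 (5-exo,6-endo isomer drawn) | C=C[C@@](C)(O[Si](CC)(CC)CC)CC[C@]1(Cl)C(=O)[C@H]2[C@@H](S(=O)(=O)c3ccccc3)[C@H](S(=O)(=O)c3ccccc3)[C@]1(C)O2
F2 | step 8 | 5,6-didehydro analogue of 16: 4-methyl-3-endo-{(3S)-3-methyl-3-[(triethylsilyl)oxy]pent-4-en-1-yl}-7-oxabicyclo[2.2.1]hept-5-en-2-one | C=C[C@@](C)(O[Si](CC)(CC)CC)CC[C@H]1C(=O)[C@H]2C=C[C@]1(C)O2
F3 | step 11 | tertiary alcohol from methyl addition to 16 (2-exo-methyl, 2-endo-hydroxy) | C=C[C@@](C)(O[Si](CC)(CC)CC)CC[C@H]1[C@@](C)(O)[C@H]2CC[C@]1(C)O2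
F4 | step 11 | methyl oxalate of F3 | C=C[C@@](C)(O[Si](CC)(CC)CC)CC[C@H]1[C@@](C)(OC(=O)C(=O)OC)[C@H]2CC[C@]1(C)O2
F5 | step 11 | cesium oxalate of F3 | C=C[C@@](C)(O[Si](CC)(CC)CC)CC[C@H]1[C@@](C)(OC(=O)C(=O)[O-])[C@H]2CC[C@]1(C)O2.[Cs+]
F6 | step 11 | methyl ester corresponding to aldehyde 19 | C=C[C@@](C)(O[Si](CC)(CC)CC)CC[C@H]1[C@](C)(CCC(=O)OC)[C@H]2CC[C@]1(C)O2
F7 | step 15 | chlorohydrin from 21: (3R)-4-chloro-3-hydroxy-4-methylpentyl side chain | C=C[C@@](C)(O[Si](CC)(CC)CC)CC[C@H]1[C@](C)(CC[C@@H](O)C(C)(C)Cl)[C@H]2CC[C@]1(C)O2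
F8 | step 15 | chloromethanesulfonate of F7 | C=C[C@@](C)(O[Si](CC)(CC)CC)CC[C@H]1[C@](C)(CC[C@@H](OS(=O)(=O)CCl)C(C)(C)Cl)[C@H]2CC[C@]1(C)O2
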